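**Retrosynthetic overview**
1. Diaporindene H 35 ⇐ bis-silyl indane 33 (desilylation, benzylic oxidation) ⇐ C3–C3a disconnection to phenol allylic carbonate 30. The strategy rests on ring A (the indane benzene ring): C3a is para to the C6 hydroxyl, so the phenoxide is nucleophilic at the very carbon that must bond to C3 of an allylpalladium spanning C3–C2–C(CH3)2.
2. 30 ⇐ tertiary allylic alcohol 27 ⇐ acrylate 25 ⇐ 3,3-diaryl ester 21. C1 is set in 21 by Rh/chiral-diene 1,4-addition of benzodioxanylboronic acid 20 to cinnamate 5 (Heck product from 1).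
3. 20 ⇐ (S)-benzodioxane bromide 16 ⇐ epoxide 14 (phenoxide 6-exo opening of a Shi epoxide). The two catechol oxygens are told apart by starting from symmetric 2,6-dibromo-4-methylphenol 6 and turning one bromine into OH.
4. Ring order: dioxane ring (step 8), then the cyclopentane ring of the indane (step 16). Ring A and ring B (the benzodioxane benzene ring) come from the starting materials.

Key step: step 16

**Remarks**
- Indane numbering used throughout: C1 (aryl-bearing CH), C2 (isopropylidene), C3 (CH2), C3a, C4, C5, C6 (OH), C7 (CHO or CH2O), C7a.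
- Abbreviations: TBS = tert-butyldimethylsilyl, TES = triethylsilyl, ArA = 3-(TBSO)-2-(TBSOCH2)phenyl, ArB = (3S)-7-methyl-3-[2-(TES-oxy)propan-2-yl]-2,3-dihydro-1,4-benzodioxin-5-yl.
- Assumption: (S,S)-Ph-bod* is taken to deliver the aryl group to the si face of the β-carbon of cinnamate 5; if the sense proves opposite, the (R,R) ligand is used.
- Assumption: the D-fructose-derived Shi ketone is taken to give the (R) epoxide from the prenyl ether, as the spiro transition-state model predicts for trisubstituted alkenes.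

**Route**

Step 1
Reactants: 1 2-bromo-6-hydroxybenzaldehyde
Product: 2 3-bromo-2-(hydroxymethyl)phenol
Conditions: NaBH4, MeOH, 0 °C
Reagents that add atoms: none
Why: Borohydride reduction of the aryl aldehyde stores the future C7 aldehyde as a benzylic alcohol that tolerates the later organometallic steps.

Step 2
Reactants: 2 3-bromo-2-(hydroxymethyl)phenol
Product: 3 1-bromo-3-(TBSO)-2-[(TBSO)methyl]benzene
Conditions: TBSCl (2.5 equiv), imidazole, DMF, rt
Reagents that add atoms: tert-butyldimethylsilyl chloride, CC(C)(C)[Si](C)(C)Cl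
Why: Imidazole-promoted silylation protects both hydroxyls in one operation, and the aryl silyl ether can later be cleaved selectively in the presence of the alkyl one.

Step 3
Reactants: 3 1-bromo-3-(TBSO)-2-[(TBSO)methyl]benzene; 4 methyl acrylate
Product: 5 methyl (E)-3-ArA-prop-2-enoate
Conditions: Pd(OAc)2 (5 mol%), P(o-tol)3 (10 mol%), Et3N, DMF, 100 °C
Reagents that add atoms: none
Why: The Heck reaction of an aryl bromide with an acrylate should give the (E)-cinnamate, and silyl ethers tolerate the amine base.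

Step 4
Reactants: 6 2,6-dibromo-4-methylphenol; 7 allyl bromide
Product: 8 1,3-dibromo-5-methyl-2-(prop-2-en-1-yloxy)benzene
Conditions: K2CO3, DMF, 50 °C
Reagents that add atoms: none
Why: Williamson etherification of the symmetric phenol masks the oxygen para to methyl (the future dioxane O bonded to the stereocentre) with a group that is stable to base and organolithiums and is removable under neutral palladium catalysis.

Step 5
Reactants: 8 1,3-dibromo-5-methyl-2-(prop-2-en-1-yloxy)benzene
Product: 11 3-bromo-5-methyl-2-(prop-2-en-1-yloxy)phenol, via aryllithium 9 (not isolated), via lithium aryltrimethoxyborate 10 (not isolated)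
Conditions: n-BuLi (1.0 equiv), THF, −78 °C; B(OMe)3, −78 °C to rt; then H2O2, AcOH, 0 °C to rt
Reagents that add atoms: hydrogen peroxide, OO
Why: Bromine–lithium exchange of one of two equivalent bromines, borate trapping and oxidation of the C–B bond should give a catechol whose two oxygens are distinguished without any regiochemical choice.

Step 6
Reactants: 11 3-bromo-5-methyl-2-(prop-2-en-1-yloxy)phenol; 12 prenyl bromide
Product: 13 1-bromo-5-methyl-3-[(3-methylbut-2-en-1-yl)oxy]-2-(prop-2-en-1-yloxy)benzene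
Conditions: K2CO3, DMF, rt
Reagents that add atoms: none
Why: Williamson etherification (SN2 at the primary allylic carbon) places the prenyl group on the oxygen meta to methyl, which must end up bonded to the dioxane CH2.

Step 7
Reactants: 13 1-bromo-5-methyl-3-[(3-methylbut-2-en-1-yl)oxy]-2-(prop-2-en-1-yloxy)benzene
Product: 14 (3R)-3-{[3-bromo-5-methyl-2-(prop-2-en-1-yloxy)phenoxy]methyl}-2,2-dimethyloxirane
Conditions: D-fructose-derived Shi ketone (30 mol%), KHSO5 (as 2KHSO5·KHSO4·K2SO4), K2CO3, Bu4NHSO4, MeCN/CH2(OMe)2/aq. Na2B4O7 buffer, 0 °C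
Reagents that add atoms: potassium peroxymonosulfate, [K+].[O-]S(=O)(=O)OO
Why: Shi asymmetric epoxidation should oxidise the electron-rich trisubstituted alkene far faster than the monosubstituted allyl ether, and the chiral dioxirane sets the (R) centre through the spiro transition state.

Step 8
Reactants: 14 (3R)-3-{[3-bromo-5-methyl-2-(prop-2-en-1-yloxy)phenoxy]methyl}-2,2-dimethyloxirane
Product: 16 2-[(2S)-8-bromo-6-methyl-2,3-dihydro-1,4-benzodioxin-2-yl]propan-2-ol, via epoxy phenol 15 (not isolated)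
Conditions: Pd(PPh3)4 (5 mol%), K2CO3, MeOH, rt then 50 °C
Reagents that add atoms: none
Why: Tsuji–Trost transfer of the allyl group to methoxide frees the phenoxide, which should open the epoxide at its secondary carbon in a 6-exo-tet SN2 reaction with inversion, turning the (R) epoxide carbon into the (S) dioxane carbon.

Step 9
Reactants: 16 2-[(2S)-8-bromo-6-methyl-2,3-dihydro-1,4-benzodioxin-2-yl]propan-2-ol
Product: 17 {[2-[(2S)-8-bromo-6-methyl-2,3-dihydro-1,4-benzodioxin-2-yl]propan-2-yl]oxy}triethylsilane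
Conditions: TESOTf, 2,6-lutidine, CH2Cl2, −78 to 0 °C
Reagents that add atoms: triethylsilyl trifluoromethanesulfonate, CC[Si](CC)(CC)OS(=O)(=O)C(F)(F)F
Why: Silyl triflate silylation of the tertiary alcohol keeps it from competing with the allylic tertiary alcohol in the later carbonate formation.

Step 10
Reactants: 17 {[2-[(2S)-8-bromo-6-methyl-2,3-dihydro-1,4-benzodioxin-2-yl]propan-2-yl]oxy}triethylsilane
Product: 20 ArB-boronic acid, via aryllithium 18 (not isolated), via lithium aryltriisopropoxyborate 19 (not isolated)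
Conditions: n-BuLi, THF, −78 °C; B(Oi-Pr)3, −78 °C to rt; aq. NH4Cl
Reagents that add atoms: triisopropyl borate, CC(C)OB(OC(C)C)OC(C)C; water, O
Why: Bromine–lithium exchange and borate trapping followed by mild hydrolysis is the standard route to an arylboronic acid, and the silyl ether and dioxane are inert at −78 °C.

Step 11
Reactants: 5 methyl (E)-3-ArA-prop-2-enoate; 20 ArB-boronic acid
Product: 21 methyl (3S)-3-ArA-3-ArB-propanoate
Conditions: [Rh(acac)(C2H4)2] (5 mol%), (S,S)-Ph-bod* (5.5 mol%), KOH (10 mol%), 1,4-dioxane/H2O (10:1), 50 °C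
Reagents that add atoms: none
Why: In the Hayashi–Miyaura reaction the aryl–rhodium species bearing the chiral diene should insert the enoate on the si face of its β-carbon and so set C1 as (S) under catalyst control, the remote dioxane centre having no say.

Step 12
Reactants: 21 methyl (3S)-3-ArA-3-ArB-propanoate
Product: 25 methyl 2-[(S)-ArA(ArB)methyl]prop-2-enoate, via lithium enolate 22 (not isolated), via Mannich base 23 (not isolated), via trimethylammonium iodide 24 (not isolated)
Conditions: LiN(i-Pr)2, THF, −78 °C; CH2=NMe2+ I−, −78 °C to rt; then MeI, MeOH, rt; then DBU, CH2Cl2, rt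
Reagents that add atoms: N,N-dimethylmethyleneiminium iodide, C=[N+](C)C.[I-]
Why: Eschenmoser methylenation (enolate Mannich reaction, N-methylation, E1cB loss of trimethylamine) adds the carbon that becomes C3, while the much less acidic C1–H is left alone.

Step 13
Reactants: 25 methyl 2-[(S)-ArA(ArB)methyl]prop-2-enoate
Product: 27 3-[(R)-ArA(ArB)methyl]-2-methylbut-3-en-2-ol, via methyl enone 26 (not isolated)
Conditions: MeLi (3 equiv), CeCl3 (3 equiv), THF, −78 °C
Reagents that add atoms: methyllithium, [Li]C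
Why: Double organocerium addition to the ester should go cleanly 1,2 at both the ester and the intermediate enone, because the cerium reagent is weakly basic and carbonyl-selective (the descriptor at C1 changes only through priorities).

Step 14
Reactants: 27 3-[(R)-ArA(ArB)methyl]-2-methylbut-3-en-2-ol
Product: 29 methyl 3-[(R)-ArA(ArB)methyl]-2-methylbut-3-en-2-yl carbonate, via lithium alkoxide 28 (not isolated)
Conditions: n-BuLi (1.05 equiv), THF, −78 °C; ClCO2Me, −78 to 0 °C
Reagents that add atoms: methyl chloroformate, COC(=O)Cl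
Why: Acylation of the lithium alkoxide with a chloroformate is the usual way to make a hindered tertiary allylic carbonate, and no other free hydroxyl is present.

Step 15
Reactants: 29 methyl 3-[(R)-ArA(ArB)methyl]-2-methylbut-3-en-2-yl carbonate
Product: 30 methyl 3-[(R)-{3-hydroxy-2-[(TBSO)methyl]phenyl}(ArB)methyl]-2-methylbut-3-en-2-yl carbonate
Conditions: Cs2CO3 (0.5 equiv), DMF/H2O (10:1), rt
Reagents that add atoms: none
Why: Carbonate-mediated hydrolysis is selective for the aryl silyl ether, because phenoxide leaves silicon far more readily than an alkoxide, so the alkyl TBS and TES ethers and the hindered tertiary carbonate should survive.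

Step 16
Reactants: 30 methyl 3-[(R)-{3-hydroxy-2-[(TBSO)methyl]phenyl}(ArB)methyl]-2-methylbut-3-en-2-yl carbonate
Product: 33 (1S)-1-ArB-7-[(TBSO)methyl]-2-(propan-2-ylidene)-2,3-dihydro-1H-inden-6-ol, via allylpalladium phenoxide 31 (not isolated), via cyclohexadienone 32 (not isolated)
Conditions: Pd2(dba)3·CHCl3 (5 mol%), PPh3 (25 mol%), MeCN (0.02 M), rt to 50 °C
Reagents that add atoms: none
Why: Zerovalent palladium ionises the tertiary allylic carbonate (Tsuji–Trost) to the allylpalladium cation spanning C3, C2 and C(CH3)2 with loss of CO2, and the methoxide so released deprotonates the phenol. The phenoxide then attacks the CH2 terminus through its para carbon C3a, a Friedel–Crafts-type allylic alkylation of a phenol, and the resulting cyclohexadienone tautomerises back to the phenol. The five-membered ring is closed in an endo sense with respect to the allyl unit, since the nucleophilic carbon is tethered to the central allyl carbon C2 through C1 and C7a and the C2–C3 bond ends up in the ring, the same topology as the ring closure that ends palladium trimethylenemethane cycloadditions. No stereocentre is created, C1 is not touched, and C3a is re-aromatised. The step needs attack at CH2 rather than at C(CH3)2, which the lower hindrance of the primary terminus and the more substituted alkene of the product favour, and it needs C- rather than O-attack, which is secured because the phenol oxygen cannot reach the allyl unit and intermolecular O-allylation is reversible under palladium. Ring B does not compete because a neutral aryl ether is not nucleophilic enough for the allylpalladium cation.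

Step 17
Reactants: 33 (1S)-1-ArB-7-[(TBSO)methyl]-2-(propan-2-ylidene)-2,3-dihydro-1H-inden-6-ol
Product: 34 (1S)-7-(hydroxymethyl)-1-[(3S)-3-(2-hydroxypropan-2-yl)-7-methyl-2,3-dihydro-1,4-benzodioxin-5-yl]-2-(propan-2-ylidene)-2,3-dihydro-1H-inden-6-ol
Conditions: Bu4NF (4 equiv), AcOH (4 equiv), THF, 0 °C to rt
Reagents that add atoms: none
Why: Fluoride cleaves both the benzylic TBS and the tertiary TES ether, and buffering with acetic acid keeps the medium too weakly basic to deprotonate the doubly benzylic, allylic C1–H.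

Step 18
Reactants: 34 (1S)-7-(hydroxymethyl)-1-[(3S)-3-(2-hydroxypropan-2-yl)-7-methyl-2,3-dihydro-1,4-benzodioxin-5-yl]-2-(propan-2-ylidene)-2,3-dihydro-1H-inden-6-ol
Product: 35 diaporindene H
Conditions: MnO2 (activated, excess), CH2Cl2, rt
Reagents that add atoms: none
Why: Manganese dioxide oxidises benzylic alcohols selectively, so the salicyl alcohol should give the salicylaldehyde while the tertiary alcohol, the phenol and the tetrasubstituted alkene are untouched.

**Compound list**
1 | 2-bromo-6-hydroxybenzaldehyde | O=Cc1c(O)cccc1Br | starting material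
2 | 3-bromo-2-(hydroxymethyl)phenol | OCc1c(O)cccc1Br | intermediate
3 | 1-bromo-3-(tert-butyldimethylsilyloxy)-2-[(tert-butyldimethylsilyloxy)methyl]benzene | CC(C)(C)[Si](C)(C)OCc1c(O[Si](C)(C)C(C)(C)C)cccc1Br | intermediate
4 | methyl acrylate | C=CC(=O)OC | starting material
5 | methyl (E)-3-{3-(TBSO)-2-[(TBSO)methyl]phenyl}prop-2-enoate | COC(=O)/C=C/c1cccc(O[Si](C)(C)C(C)(C)C)c1CO[Si](C)(C)C(C)(C)C | intermediate
6 | 2,6-dibromo-4-methylphenol | Cc1cc(Br)c(O)c(Br)c1 | starting material
7 | allyl bromide | C=CCBr | starting material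
8 | 1,3-dibromo-5-methyl-2-(prop-2-en-1-yloxy)benzene | C=CCOc1c(Br)cc(C)cc1Br | intermediate
9 | [3-bromo-5-methyl-2-(prop-2-en-1-yloxy)phenyl]lithium | C=CCOc1c(Br)cc(C)cc1[Li] | intermediate
10 | lithium [3-bromo-5-methyl-2-(prop-2-en-1-yloxy)phenyl]trimethoxyborate | C=CCOc1c(Br)cc(C)cc1[B-](OC)(OC)OC.[Li+] | intermediate
11 | 3-bromo-5-methyl-2-(prop-2-en-1-yloxy)phenol | C=CCOc1c(Br)cc(C)cc1O | intermediate
12 | prenyl bromide | CC(C)=CCBr | starting material
13 | 1-bromo-5-methyl-3-[(3-methylbut-2-en-1-yl)oxy]-2-(prop-2-en-1-yloxy)benzene | C=CCOc1c(Br)cc(C)cc1OCC=C(C)C | intermediate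
14 | (3R)-3-{[3-bromo-5-methyl-2-(prop-2-en-1-yloxy)phenoxy]methyl}-2,2-dimethyloxirane | CC1(C)O[C@@H]1COc1cc(C)cc(Br)c1OCC=C | intermediate
15 | 2-bromo-6-{[(2R)-3,3-dimethyloxiran-2-yl]methoxy}-4-methylphenol | CC1(C)O[C@@H]1COc1cc(C)cc(Br)c1O | intermediate
16 | 2-[(2S)-8-bromo-6-methyl-2,3-dihydro-1,4-benzodioxin-2-yl]propan-2-ol | Cc1cc(Br)c2O[C@H](C(C)(C)O)COc2c1 | intermediate
17 | {[2-[(2S)-8-bromo-6-methyl-2,3-dihydro-1,4-benzodioxin-2-yl]propan-2-yl]oxy}triethylsilane | Cc1cc(Br)c2O[C@H](C(C)(C)O[Si](CC)(CC)CC)COc2c1 | intermediate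
18 | {(3S)-7-methyl-3-[2-(triethylsilyloxy)propan-2-yl]-2,3-dihydro-1,4-benzodioxin-5-yl}lithium | Cc1cc([Li])c2O[C@H](C(C)(C)O[Si](CC)(CC)CC)COc2c1 | intermediate
19 | lithium {(3S)-7-methyl-3-[2-(triethylsilyloxy)propan-2-yl]-2,3-dihydro-1,4-benzodioxin-5-yl}triisopropoxyborate | Cc1cc([B-](OC(C)C)(OC(C)C)OC(C)C)c2O[C@H](C(C)(C)O[Si](CC)(CC)CC)COc2c1.[Li+] | intermediate
20 | {(3S)-7-methyl-3-[2-(triethylsilyloxy)propan-2-yl]-2,3-dihydro-1,4-benzodioxin-5-yl}boronic acid | Cc1cc(B(O)O)c2O[C@H](C(C)(C)O[Si](CC)(CC)CC)COc2c1 | intermediate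
21 | methyl (3S)-3-ArA-3-ArB-propanoate | COC(=O)C[C@@H](c1cccc(O[Si](C)(C)C(C)(C)C)c1CO[Si](C)(C)C(C)(C)C)c1cc(C)cc2c1O[C@H](C(C)(C)O[Si](CC)(CC)CC)CO2 | intermediate
22 | lithium enolate of 21 | COC(O[Li])=C[C@@H](c1cccc(O[Si](C)(C)C(C)(C)C)c1CO[Si](C)(C)C(C)(C)C)c1cc(C)cc2c1O[C@H](C(C)(C)O[Si](CC)(CC)CC)CO2 | intermediate
23 | methyl (3S)-2-[(dimethylamino)methyl]-3-ArA-3-ArB-propanoate (both C2 epimers) | COC(=O)C(CN(C)C)[C@@H](c1cccc(O[Si](C)(C)C(C)(C)C)c1CO[Si](C)(C)C(C)(C)C)c1cc(C)cc2c1O[C@H](C(C)(C)O[Si](CC)(CC)CC)CO2 | intermediate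
24 | N-methyl trimethylammonium iodide of 23 | COC(=O)C(C[N+](C)(C)C)[C@@H](c1cccc(O[Si](C)(C)C(C)(C)C)c1CO[Si](C)(C)C(C)(C)C)c1cc(C)cc2c1O[C@H](C(C)(C)O[Si](CC)(CC)CC)CO2.[I-] | intermediate
25 | methyl 2-[(S)-ArA(ArB)methyl]prop-2-enoate | C=C(C(=O)OC)[C@@H](c1cccc(O[Si](C)(C)C(C)(C)C)c1CO[Si](C)(C)C(C)(C)C)c1cc(C)cc2c1O[C@H](C(C)(C)O[Si](CC)(CC)CC)CO2 | intermediate
26 | 3-[(S)-ArA(ArB)methyl]but-3-en-2-one | C=C(C(C)=O)[C@@H](c1cccc(O[Si](C)(C)C(C)(C)C)c1CO[Si](C)(C)C(C)(C)C)c1cc(C)cc2c1O[C@H](C(C)(C)O[Si](CC)(CC)CC)CO2 | intermediate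
27 | 3-[(R)-ArA(ArB)methyl]-2-methylbut-3-en-2-ol | C=C(C(C)(C)O)[C@@H](c1cccc(O[Si](C)(C)C(C)(C)C)c1CO[Si](C)(C)C(C)(C)C)c1cc(C)cc2c1O[C@H](C(C)(C)O[Si](CC)(CC)CC)CO2 | intermediate
28 | lithium alkoxide of 27 | C=C(C(C)(C)O[Li])[C@@H](c1cccc(O[Si](C)(C)C(C)(C)C)c1CO[Si](C)(C)C(C)(C)C)c1cc(C)cc2c1O[C@H](C(C)(C)O[Si](CC)(CC)CC)CO2 | intermediate
29 | methyl 3-[(R)-ArA(ArB)methyl]-2-methylbut-3-en-2-yl carbonate | C=C(C(C)(C)OC(=O)OC)[C@@H](c1cccc(O[Si](C)(C)C(C)(C)C)c1CO[Si](C)(C)C(C)(C)C)c1cc(C)cc2c1O[C@H](C(C)(C)O[Si](CC)(CC)CC)CO2 | intermediate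
30 | methyl 3-[(R)-{3-hydroxy-2-[(TBSO)methyl]phenyl}(ArB)methyl]-2-methylbut-3-en-2-yl carbonate (key-step precursor) | C=C(C(C)(C)OC(=O)OC)[C@@H](c1cccc(O)c1CO[Si](C)(C)C(C)(C)C)c1cc(C)cc2c1O[C@H](C(C)(C)O[Si](CC)(CC)CC)CO2 | intermediate
31 | bis(triphenylphosphine)allylpalladium cation with internal phenoxide, allyl unit C3–C2–C(CH3)2, drawn as its C3-bound form | CC(C)=C(C[Pd+](P(c1ccccc1)(c1ccccc1)c1ccccc1)P(c1ccccc1)(c1ccccc1)c1ccccc1)[C@@H](c1cccc([O-])c1CO[Si](C)(C)C(C)(C)C)c1cc(C)cc2c1O[C@H](C(C)(C)O[Si](CC)(CC)CC)CO2 | intermediate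
32 | (1S)-1-ArB-7-[(TBSO)methyl]-2-(propan-2-ylidene)-1,2,3,3a-tetrahydro-6H-inden-6-one (cyclohexadienone, C3a unassigned) | CC(C)=C1CC2C=CC(=O)C(CO[Si](C)(C)C(C)(C)C)=C2[C@H]1c1cc(C)cc2c1O[C@H](C(C)(C)O[Si](CC)(CC)CC)CO2 | intermediate
33 | (1S)-1-ArB-7-[(TBSO)methyl]-2-(propan-2-ylidene)-2,3-dihydro-1H-inden-6-ol (key-step product) | CC(C)=C1Cc2ccc(O)c(CO[Si](C)(C)C(C)(C)C)c2[C@H]1c1cc(C)cc2c1O[C@H](C(C)(C)O[Si](CC)(CC)CC)CO2 | intermediate
34 | (1S)-7-(hydroxymethyl)-1-[(3S)-3-(2-hydroxypropan-2-yl)-7-methyl-2,3-dihydro-1,4-benzodioxin-5-yl]-2-(propan-2-ylidene)-2,3-dihydro-1H-inden-6-ol | CC(C)=C1Cc2ccc(O)c(CO)c2[C@H]1c1cc(C)cc2c1O[C@H](C(C)(C)O)CO2 | intermediate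
35 | diaporindene H, (1S)-6-hydroxy-1-[(3S)-3-(2-hydroxypropan-2-yl)-7-methyl-2,3-dihydro-1,4-benzodioxin-5-yl]-2-(propan-2-ylidene)-2,3-dihydro-1H-indene-7-carbaldehyde | CC(C)=C1Cc2ccc(O)c(C=O)c2[C@H]1c1cc(C)cc2c1O[C@H](C(C)(C)O)CO2 | target

**Step count**
Total: 18 steps. Longest linear sequence: 15 steps (steps 4–10 from 2,6-dibromo-4-methylphenol, then steps 11–18). The arm from 2-bromo-6-hydroxybenzaldehyde is 3 steps before the union.

**Steps most likely to fail**

Step 16 (key step). The endo closure onto the allylpalladium is geometrically demanding. The intermediate may instead be attacked at the C(CH3)2 terminus, lose a proton to give a diene, or undergo intermolecular O-allylation faster than it cyclises. Fallback, a palladium-free SN2 closure of the same bond: it sets out from tertiary alcohol 27. SOCl2 with 2,6-lutidine in Et2O at −20 °C should convert 27 with allylic transposition into the primary allylic chloride F1. Cs2CO3 in wet DMF at high dilution then frees the phenoxide from its aryl silyl ether, and para C-alkylation in a 5-exo-tet mode followed by tautomerisation should give indane 33, where the route is rejoined.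

Step 11. Transmetalation of the ortho-alkoxy boronic acid and insertion of the ortho-substituted cinnamate are both slow. Protodeboronation may therefore outrun addition, and facial selectivity may erode at the higher temperature then needed. Fallback, an auxiliary-controlled cuprate addition instead of catalytic boron chemistry: it sets out from bromides 3 and 17. Heck coupling of 3 with commercial (4S)-3-acryloyl-4-phenyl-1,3-oxazolidin-2-one (C=CC(=O)N1[C@@H](c2ccccc2)COC1=O; Pd(OAc)2, P(o-tol)3, Et3N) gives the cinnamoyl imide F2. Bromide 17 is converted with Mg in THF into the arylmagnesium bromide F3. Addition of F3 to F2 with CuBr·SMe2 (THF/Me2S, −40 °C), anti to the 4-phenyl group of the chelated imide, should give the 3,3-diaryl imide F4. MeOMgBr in MeOH/CH2Cl2 at 0 °C then exchanges the auxiliary for methoxide and gives ester 21, where the route is rejoined.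

Step 7. An allylic aryl ether is not an ideal substrate for the dioxirane, so incomplete facial discrimination would leave the minor enantiomer, which later becomes a diastereomer; some oxidation of the allyl ether is also possible. Fallback, stereocontrol moved to an allylic alcohol: it sets out from phenol 11 and bypasses 13. Sharpless asymmetric epoxidation of prenol (CC(C)=CCO; Ti(Oi-Pr)4, D-(−)-diethyl tartrate, t-BuOOH, 4 Å sieves, CH2Cl2, −20 °C) gives [(2R)-3,3-dimethyloxiran-2-yl]methanol F5. Mitsunobu etherification of 11 with F5 (PPh3, DIAD, THF) at the primary carbon leaves the stereocentre untouched and gives epoxide 14, where the route is rejoined.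

**Further compounds**
F1 | step 16 | 1-chloro-2-[(S)-ArA(ArB)methyl]-3-methylbut-2-ene | ClCC(=C(C)C)[C@@H](c1cccc(O[Si](C)(C)C(C)(C)C)c1CO[Si](C)(C)C(C)(C)C)c1cc(C)cc2c1O[C@H](C(C)(C)O[Si](CC)(CC)CC)CO2
F2 | step 11 | (4S)-3-[(E)-3-ArA-prop-2-enoyl]-4-phenyl-1,3-oxazolidin-2-one | O=C(/C=C/c1cccc(O[Si](C)(C)C(C)(C)C)c1CO[Si](C)(C)C(C)(C)C)N1[C@@H](c2ccccc2)COC1=O
F3 | step 11 | ArB-magnesium bromide | Cc1cc([Mg]Br)c2O[C@H](C(C)(C)O[Si](CC)(CC)CC)COc2c1
F4 | step 11 | (4S)-3-[(3S)-3-ArA-3-ArB-propanoyl]-4-phenyl-1,3-oxazolidin-2-one | O=C(C[C@@H](c1cccc(O[Si](C)(C)C(C)(C)C)c1CO[Si](C)(C)C(C)(C)C)c1cc(C)cc2c1O[C@H](C(C)(C)O[Si](CC)(CC)CC)CO2)N1[C@@H](c2ccccc2)COC1=O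
F5 | step 7 | [(2R)-3,3-dimethyloxiran-2-yl]methanol | CC1(C)O[C@@H]1CO
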